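Cuts: the ring A phenol is first masked again as its MOM ether. The main cut is the bond between the diaryl ketone carbon and ring A. That ring carbon goes back to a phenol C–OH, and the ketone carbon becomes the acyl carbon of a ring B hydrazide condensed on the formyl group.
Enabling feature: on ring A the formyl carbon and the ketone carbon sit on neighbouring ring carbons (a 1,2-diacylbenzene), with C–OH on the formyl side and C–prenyl on the ketone side. This is 2,6-dihydroxy-3-prenylbenzaldehyde with its C2 hydroxyl replaced ipso by the ring B aroyl group, which is the change Pb(OAc)4 brings about in an o-hydroxyaryl N-acylhydrazone.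
Further cuts: the ring A C3–CH2 (prenyl) bond goes back to an O-(1,1-dimethylallyl) ether (Claisen). The two alkyl C–O bonds of the 1,4-dioxane go back to 2,3-dihydroxy-5-methylbenzaldehyde and a C5 epoxy tosylate.
Forward order: both benzene rings are bought, and the dioxane is the only ring made, closed early on ring B. The halves are then joined by a C=N bond and fused by the ketone C–C bond, after which only the MOM group is removed.
Stereochemistry: the single centre comes from Sharpless epoxidation of prenol ((S), L-(+)-tartrate). It is inverted once, to (R), when a phenoxide opens the epoxide, and no later step touches it.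

Key step: step 13

Assumption: the centre in the given SMILES reads as (R). The enantiomeric purity set by the catalytic epoxidation is carried through, and hydrazide 11, expected to be crystalline, is the point for enrichment if needed.

Step 1
Reactants: 1 creosol (2-methoxy-4-methylphenol)
Product: 2 2-hydroxy-3-methoxy-5-methylbenzaldehyde
Conditions: MgCl2, Et3N, (CH2O)n, MeCN, reflux; then 1 M HCl
Reagents that add atoms: paraformaldehyde (as formaldehyde), C=O
Why: Casnati–Skattebøl ortho-formylation, in which the magnesium phenoxide of 1 guides formaldehyde to the carbon next to the oxygen and a second formaldehyde accepts the hydride, can only strike C6 because the other ortho carbon carries OMe and the para carbon carries CH3.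

Step 2
Reactants: 2 2-hydroxy-3-methoxy-5-methylbenzaldehyde
Product: 3 2,3-dihydroxy-5-methylbenzaldehyde
Conditions: BBr3, CH2Cl2, −78 °C to rt; then H2O
Reagents that add atoms: none
Why: Lewis acid cleavage of an aryl methyl ether with BBr3, well known for o-vanillin-type substrates, is helped by binding of boron to the neighbouring phenol oxygen and leaves the aldehyde and the ring methyl group alone at low temperature.

Step 3
Reactants: 4 prenol (3-methylbut-2-en-1-ol)
Product: 5 [(2S)-3,3-dimethyloxiran-2-yl]methanol
Conditions: Ti(OiPr)4 (5 mol %), L-(+)-DIPT (6 mol %), t-BuOOH, 4 Å MS, CH2Cl2, −20 °C; non-aqueous work-up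
Reagents that add atoms: tert-butyl hydroperoxide, CC(C)(C)OO
Why: Katsuki–Sharpless asymmetric epoxidation in its catalytic form with sieves, where the L-(+)-tartrate titanium complex delivers oxygen to the alkene face that makes the oxirane CH carbon (S), the usual sense for allylic alcohols of this substitution pattern.

Step 4
Reactants: 5 [(2S)-3,3-dimethyloxiran-2-yl]methanol
Product: 6 [(2S)-3,3-dimethyloxiran-2-yl]methyl 4-methylbenzenesulfonate
Conditions: TsCl, Et3N, DMAP (cat.), CH2Cl2, −10 to 0 °C
Reagents that add atoms: 4-toluenesulfonyl chloride, Cc1ccc(cc1)S(=O)(=O)Cl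
Why: Routine sulfonylation of a primary alcohol with mild amine base in the cold, which leaves the oxirane and its stereocentre untouched and turns the small polar alcohol into an easily handled bis-electrophile.

Step 5
Reactants: 3 2,3-dihydroxy-5-methylbenzaldehyde; 6 [(2S)-3,3-dimethyloxiran-2-yl]methyl 4-methylbenzenesulfonate
Product: 8 (3R)-3-(2-hydroxypropan-2-yl)-7-methyl-2,3-dihydro-1,4-benzodioxine-5-carbaldehyde, via epoxy ether 7 (not isolated)
Conditions: NaH (2.1 equiv), DMSO, rt; 6, rt; then 60 °C; H2O quench
Reagents that add atoms: none
Why: Regioselective alkylation of a catechol dianion followed by 6-exo-tet epoxide opening (the benzodioxane annulation known for glycidyl sulfonates), in which the C3 oxide, not conjugated with the formyl group and so the stronger nucleophile, displaces the primary tosylate to give 7, whose formyl-stabilised C2 oxide on warming attacks the less substituted (secondary) oxirane carbon from the rear, turning (S) into (R) and releasing the tertiary alkoxide.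

Step 6
Reactants: 8 (3R)-3-(2-hydroxypropan-2-yl)-7-methyl-2,3-dihydro-1,4-benzodioxine-5-carbaldehyde
Product: 9 (3R)-3-(2-hydroxypropan-2-yl)-7-methyl-2,3-dihydro-1,4-benzodioxine-5-carboxylic acid
Conditions: NaClO2, NaH2PO4, 2-methylbut-2-ene, t-BuOH/H2O, 0 °C to rt
Reagents that add atoms: sodium chlorite, [O-]Cl=O.[Na+]
Why: Pinnick oxidation converts the aryl aldehyde into the acid under buffered conditions, the alkene scavenger removing HOCl before it can chlorinate the electron-rich ring, and neither the tertiary alcohol nor the ether stereocentre can react.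

Step 7
Reactants: 9 (3R)-3-(2-hydroxypropan-2-yl)-7-methyl-2,3-dihydro-1,4-benzodioxine-5-carboxylic acid
Product: 11 (3R)-3-(2-hydroxypropan-2-yl)-7-methyl-2,3-dihydro-1,4-benzodioxine-5-carbohydrazide, via acyl imidazolide 10 (not isolated)
Conditions: CDI, THF, rt; then added to N2H4·H2O (excess), THF, 0 °C to rt
Reagents that add atoms: hydrazine (as hydrate), NN
Why: Activation of the acid as its imidazolide followed by acyl substitution with excess hydrazine is a standard hydrazide synthesis, inverse addition suppressing double acylation and the hindered tertiary alcohol being too slow to compete.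

Step 8
Reactants: 12 2,6-dihydroxybenzaldehyde
Product: 13 2-hydroxy-6-(methoxymethoxy)benzaldehyde
Conditions: MOMCl (1.05 equiv), i-Pr2NEt, CH2Cl2, 0 °C
Reagents that add atoms: chloromethyl methyl ether, COCCl
Why: Williamson-type acetal alkylation of one of two equivalent phenols, which should stop after the first MOM group since the remaining hydroxyl is locked in a strong hydrogen bond to the formyl oxygen and only one equivalent of MOMCl is offered.

Step 9
Reactants: 13 2-hydroxy-6-(methoxymethoxy)benzaldehyde; 14 3-chloro-3-methylbut-1-yne
Product: 15 2-(methoxymethoxy)-6-[(2-methylbut-3-yn-2-yl)oxy]benzaldehyde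
Conditions: CuCl2·2H2O (1 mol %), DBU, MeCN, 0 °C
Reagents that add atoms: none
Why: Copper-catalysed O-alkylation of a phenoxide with a tertiary propargylic chloride, a standard entry to aryl 1,1-dimethylpropargyl ethers that runs through a copper acetylide or allenylidene and therefore forms the hindered tertiary C–O bond at 0 °C, well below the temperature of chromene formation.

Step 10
Reactants: 15 2-(methoxymethoxy)-6-[(2-methylbut-3-yn-2-yl)oxy]benzaldehyde
Product: 16 2-(methoxymethoxy)-6-[(2-methylbut-3-en-2-yl)oxy]benzaldehyde
Conditions: H2 (1 atm), Lindlar catalyst, quinoline, EtOAc, rt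
Reagents that add atoms: none
Why: Lindlar semihydrogenation stops at the terminal alkene when the catalyst is poisoned with quinoline and the uptake is monitored, and it leaves the aryl aldehyde and the MOM acetal unchanged.

Step 11
Reactants: 16 2-(methoxymethoxy)-6-[(2-methylbut-3-en-2-yl)oxy]benzaldehyde
Product: 18 2-hydroxy-6-(methoxymethoxy)-3-(3-methylbut-2-en-1-yl)benzaldehyde, via ortho-dienone 17 (not isolated)
Conditions: PhMe, 110 °C
Reagents that add atoms: none
Why: Aromatic Claisen rearrangement, a [3,3] shift that turns the 1,1-dimethylallyl group end for end into a prenyl group at C3, the only ortho carbon carrying hydrogen, is speeded by the gem-dimethyl group so that neutral heating suffices and dienone 17 tautomerises to the hydrogen-bonded phenol.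

Step 12
Reactants: 11 (3R)-3-(2-hydroxypropan-2-yl)-7-methyl-2,3-dihydro-1,4-benzodioxine-5-carbohydrazide; 18 2-hydroxy-6-(methoxymethoxy)-3-(3-methylbut-2-en-1-yl)benzaldehyde
Product: 19 (E)-N-aroylhydrazone of 18 with 11 (ArA–CH=N–NH–C(=O)–ArB, free phenol ortho to the CH=N carbon)
Conditions: EtOH, 70 °C
Reagents that add atoms: none
Why: Acylhydrazone condensation of a hydrazide NH2 group on an aldehyde is fast and driven by the conjugated and hydrogen-bonded (E)-product, which should crystallise from the alcohol, and neutral conditions keep the MOM ether intact.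

Step 13
Reactants: 19 (E)-N-aroylhydrazone
Product: 22 2-{[(3R)-3-(2-hydroxypropan-2-yl)-7-methyl-2,3-dihydro-1,4-benzodioxin-5-yl]carbonyl}-6-(methoxymethoxy)-3-(3-methylbut-2-en-1-yl)benzaldehyde, via acetoxy-oxadiazoline 20 (not isolated), via azo-bridged benzodioxine 21 (not isolated)
Conditions: Pb(OAc)4 (1.05 equiv, slow addition), THF, 0 °C to rt
Reagents that add atoms: none
Why: Pb(OAc)4 oxidises the hydrazide N–H of 19, the acyl oxygen closes onto the former aldehyde carbon and acetate is taken up at the former acyl carbon, which gives the 2-acetoxy-2,5-dihydro-1,3,4-oxadiazole 20 (five-membered, transient). The ortho phenol oxygen, held within reach of that carbon, displaces the acetate to form the azo-bridged 4H-1,3-benzodioxine 21 (six-membered, transient), which loses N2; in the ylide or o-quinone-methide-like species left behind the ipso ring carbon moves from the phenol oxygen to the former acyl carbon, so the ring C–O bond is exchanged for the ring C–C(=O) bond and the aldehyde is set free again. The closest known reaction type is this same lead tetraacetate conversion of N-acylhydrazones of o-hydroxyaryl ketones and aldehydes into 1,2-diacylbenzenes and 2-acylbenzaldehydes, here applied to a more crowded member of the class. No ring of 22 is closed and no stereocentre is made, both transient rings are lost with the nitrogen, and the dioxane centre lies far from the reacting atoms. Site selectivity between the two ring A oxygens is secured by the MOM ether, which leaves only the hydroxyl next to the prenyl group able to attack. Chemoselectivity over the trisubstituted alkene, the phenol ring and the tertiary alcohol rests on the much faster N–H oxidation, which is why one equivalent of oxidant is added slowly at 0 °C.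

Step 14
Reactants: 22 MOM-protected 2-aroylbenzaldehyde
Product: 23 6-hydroxy-2-{[(3R)-3-(2-hydroxypropan-2-yl)-7-methyl-2,3-dihydro-1,4-benzodioxin-5-yl]carbonyl}-3-(3-methylbut-2-en-1-yl)benzaldehyde (target)
Conditions: 2 M aq HCl, THF, rt
Reagents that add atoms: none
Why: Acid hydrolysis of a phenolic MOM acetal, made easy by the ortho formyl group that turns the aryloxide into a good leaving group, is run in aqueous THF without alcohol or thiol so that the two carbonyl groups are not acetalised, and the freed phenol lies para to the prenyl group so it cannot close a chroman.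

Compound list
1 | creosol (2-methoxy-4-methylphenol) | COc1cc(C)ccc1O | starting material
2 | 2-hydroxy-3-methoxy-5-methylbenzaldehyde | COc1cc(C)cc(C=O)c1O | intermediate
3 | 2,3-dihydroxy-5-methylbenzaldehyde | O=Cc1cc(C)cc(O)c1O | intermediate
4 | prenol (3-methylbut-2-en-1-ol) | CC(C)=CCO | starting material
5 | [(2S)-3,3-dimethyloxiran-2-yl]methanol | CC1(C)O[C@H]1CO | intermediate
6 | [(2S)-3,3-dimethyloxiran-2-yl]methyl 4-methylbenzenesulfonate | CC1(C)O[C@H]1COS(=O)(=O)c1ccc(C)cc1 | intermediate
7 | 3-{[(2S)-3,3-dimethyloxiran-2-yl]methoxy}-2-hydroxy-5-methylbenzaldehyde (present as its sodium phenoxide, not isolated) | CC1(C)O[C@H]1COc1cc(C)cc(C=O)c1O | intermediate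
8 | (3R)-3-(2-hydroxypropan-2-yl)-7-methyl-2,3-dihydro-1,4-benzodioxine-5-carbaldehyde | O=Cc1cc(C)cc2c1O[C@@H](C(C)(C)O)CO2 | intermediate
9 | (3R)-3-(2-hydroxypropan-2-yl)-7-methyl-2,3-dihydro-1,4-benzodioxine-5-carboxylic acid | OC(=O)c1cc(C)cc2c1O[C@@H](C(C)(C)O)CO2 | intermediate
10 | N-acylimidazole of acid 9 (not isolated) | O=C(n1ccnc1)c1cc(C)cc2c1O[C@@H](C(C)(C)O)CO2 | intermediate
11 | (3R)-3-(2-hydroxypropan-2-yl)-7-methyl-2,3-dihydro-1,4-benzodioxine-5-carbohydrazide | NNC(=O)c1cc(C)cc2c1O[C@@H](C(C)(C)O)CO2 | intermediate
12 | 2,6-dihydroxybenzaldehyde | O=Cc1c(O)cccc1O | starting material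
13 | 2-hydroxy-6-(methoxymethoxy)benzaldehyde | COCOc1cccc(O)c1C=O | intermediate
14 | 3-chloro-3-methylbut-1-yne | CC(C)(Cl)C#C | starting material
15 | 2-(methoxymethoxy)-6-[(2-methylbut-3-yn-2-yl)oxy]benzaldehyde | C#CC(C)(C)Oc1cccc(OCOC)c1C=O | intermediate
16 | 2-(methoxymethoxy)-6-[(2-methylbut-3-en-2-yl)oxy]benzaldehyde | C=CC(C)(C)Oc1cccc(OCOC)c1C=O | intermediate
17 | 2-(methoxymethoxy)-5-(3-methylbut-2-en-1-yl)-6-oxocyclohexa-1,3-diene-1-carbaldehyde (racemic, not isolated) | O=CC1=C(OCOC)C=CC(CC=C(C)C)C1=O | intermediate
18 | 2-hydroxy-6-(methoxymethoxy)-3-(3-methylbut-2-en-1-yl)benzaldehyde | CC(C)=CCc1ccc(OCOC)c(C=O)c1O | intermediate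
19 | (3R)-N'-[(E)-{2-hydroxy-6-(methoxymethoxy)-3-(3-methylbut-2-en-1-yl)phenyl}methylidene]-3-(2-hydroxypropan-2-yl)-7-methyl-2,3-dihydro-1,4-benzodioxine-5-carbohydrazide | CC(C)=CCc1ccc(OCOC)c(/C=N/NC(=O)c2cc(C)cc3c2O[C@@H](C(C)(C)O)CO3)c1O | intermediate
20 | 2-acetoxy-2,5-dihydro-1,3,4-oxadiazole with the ring B aryl group on C2 and the ring A aryl group on C5 (C2 and C5 undefined, not isolated) | CC(=O)OC1(N=NC(O1)c2c(O)c(CC=C(C)C)ccc2OCOC)c3cc(C)cc4c3O[C@@H](C(C)(C)O)CO4 | intermediate
21 | 4H-1,3-benzodioxine of ring A whose C2 (bearing the ring B aryl group) and C4 (bearing H) are bridged by N=N (not isolated) | CC(C)=CCc1ccc(OCOC)c2c1OC3(N=NC2O3)c4cc(C)cc5c4O[C@@H](C(C)(C)O)CO5 | intermediate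
22 | 2-{[(3R)-3-(2-hydroxypropan-2-yl)-7-methyl-2,3-dihydro-1,4-benzodioxin-5-yl]carbonyl}-6-(methoxymethoxy)-3-(3-methylbut-2-en-1-yl)benzaldehyde | CC(C)=CCc1ccc(OCOC)c(C=O)c1C(=O)c1cc(C)cc2c1O[C@@H](C(C)(C)O)CO2 | intermediate
23 | 6-hydroxy-2-{[(3R)-3-(2-hydroxypropan-2-yl)-7-methyl-2,3-dihydro-1,4-benzodioxin-5-yl]carbonyl}-3-(3-methylbut-2-en-1-yl)benzaldehyde | CC(C)=CCc1ccc(O)c(C=O)c1C(=O)c1cc(C)cc2c1O[C@@H](C(C)(C)O)CO2 | target

Total step count: 14.
Longest linear sequence: 8 steps (1, 2, 5, 6, 7, 12, 13, 14). The branch from prenol through steps 3 and 4 is equally long, and the ring A branch needs 7.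

Steps most likely to fail

Step 13. The five-membered intermediate may aromatise by loss of acetic acid before the crowded phenol oxygen can attack. The oxidant may also be diverted into dearomatising acetoxylation of the phenol ring (Wessely type) or into attack on the prenyl alkene. The fallback makes the same aryl–carbonyl bond by cross-coupling. It sets out from 18 and 9 and comes back to the route at 22.
- Phenol 18 would be sulfonylated (Tf2O, pyridine, CH2Cl2, 0 °C) to 2-formyl-3-(methoxymethoxy)-6-(3-methylbut-2-en-1-yl)phenyl trifluoromethanesulfonate F1.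
- F1 would be stannylated (hexamethylditin, Pd(PPh3)4, LiCl, dioxane, heat) to 6-(methoxymethoxy)-3-(3-methylbut-2-en-1-yl)-2-(trimethylstannyl)benzaldehyde F2.
- Acid 9 would be condensed with 4-methylbenzenethiol (EDC, DMAP, CH2Cl2) to the S-(4-methylphenyl) thioester F3.
- Coupling of F2 with F3 under Pd(0) and copper(I) diphenylphosphinate (Liebeskind–Srogl type ketone synthesis) is neutral. It should tolerate the aldehyde, the alkene and the tertiary alcohol and give 22.

Step 5. The two oxides of the dianion may not be discriminated fully in the first alkylation. The closure by the formyl-stabilised oxide may also be slow enough for intermolecular epoxide opening or for aryl migration to the new tertiary alkoxide (Smiles type) to intervene. The fallback fixes the site with a protecting group and triggers the closure by deprotection. It sets out from 3 and 6 and comes back to the route at 8, passing through 7 in the flask.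
- One equivalent of K2CO3 in DMF would ionise only the more acidic C2 hydroxyl, and allyl bromide would give 2-(allyloxy)-3-hydroxy-5-methylbenzaldehyde F4.
- The remaining C3 phenol would be alkylated with 6 (Cs2CO3, DMF, rt) to 2-(allyloxy)-3-{[(2S)-3,3-dimethyloxiran-2-yl]methoxy}-5-methylbenzaldehyde F5.
- Pd(PPh3)4 with K2CO3 in MeOH would remove the allyl group. The freed C2 phenoxide, in a buffered protic medium, would close the dioxane with the same inversion.

Step 9. O-alkylation of the hydrogen-bonded phenol flanked by the formyl group may be slower than base-induced elimination of the tertiary chloride. Any warming invites premature sigmatropic cyclisation of the propargyl ether. The fallback replaces the propargylation and the semihydrogenation by one π-allyl substitution. It sets out from 13 and comes back to the route at 16. Phenol 13 would be treated with tert-butyl 2-methylbut-3-en-2-yl carbonate and Pd(PPh3)4 in THF at 0 °C (Tsuji–Trost O-allylation, kinetic attack at the tertiary terminus). This should give the 1,1-dimethylallyl ether directly, and no compound outside the list is made (F0).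

Further compounds
F1 | step 13 | 2-formyl-3-(methoxymethoxy)-6-(3-methylbut-2-en-1-yl)phenyl trifluoromethanesulfonate | CC(C)=CCc1ccc(OCOC)c(C=O)c1OS(=O)(=O)C(F)(F)F
F2 | step 13 | 6-(methoxymethoxy)-3-(3-methylbut-2-en-1-yl)-2-(trimethylstannyl)benzaldehyde | CC(C)=CCc1ccc(OCOC)c(C=O)c1[Sn](C)(C)C
F3 | step 13 | S-(4-methylphenyl) (3R)-3-(2-hydroxypropan-2-yl)-7-methyl-2,3-dihydro-1,4-benzodioxine-5-carbothioate | Cc1ccc(cc1)SC(=O)c1cc(C)cc2c1O[C@@H](C(C)(C)O)CO2
F4 | step 5 | 2-(allyloxy)-3-hydroxy-5-methylbenzaldehyde | C=CCOc1c(O)cc(C)cc1C=O
F5 | step 5 | 2-(allyloxy)-3-{[(2S)-3,3-dimethyloxiran-2-yl]methoxy}-5-methylbenzaldehyde | CC1(C)O[C@H]1COc1cc(C)cc(C=O)c1OCC=C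
F0 | step 9 | none | none
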